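**Plan**
- Target: a 5-hydroxy-6,7-dimethoxyflavone carrying a 5-hydroxy-2,3-dimethoxyphenyl ring B. It has no stereocentre, so no stereocontrol is required.
- Retrosynthesis: the free O5–H and O5'–H come from a 5-methyl and a 5'-benzyl ether. Ring C is opened at O1–C2 to an ortho-hydroxyaryl ynone. Then O1–C8a and C4–C4a are cut together, giving 3,4,5-trimethoxybenzyne and an arylpropiolic acid.
- Enabling feature: on ring A, O1 (on C8a) and C4 (on C4a) sit on neighbouring carbons, and C4a lies next to the oxygen-bearing C5. This is what a 3-methoxyaryne takes up when it inserts into the acyl C–O bond of a carboxylic acid.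
- Forward: the ring A aryne precursor takes 2 steps from 3,4,5-trimethoxyphenol and the ring B propiolic acid 5 steps from 3-bromo-4,5-dimethoxybenzaldehyde. The insertion joins them without forming a ring, ring C then closes by 6-endo oxa-Michael addition, and BCl3 unmasks both phenols.

Key step: step 8

Remark: should part of the ynone formed in the key step already close to the flavone in the same pot, the mixture is carried into the following step, which converges it.

**Step 1**
Reactants: 1 3,4,5-trimethoxyphenol
Product: 2 2-bromo-3,4,5-trimethoxyphenol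
Conditions: NBS (1.0 equiv), CH2Cl2, −78 °C to 0 °C
Reagents that add atoms: N-bromosuccinimide, O=C1CCC(=O)N1Br
Why: Electrophilic aromatic bromination directed by the phenol; the para position is blocked and the two ortho positions are equivalent, so one equivalent of NBS at low temperature should give a single monobromide.

**Step 2**
Reactants: 2 2-bromo-3,4,5-trimethoxyphenol
Product: 5 3,4,5-trimethoxy-2-(trimethylsilyl)phenyl trifluoromethanesulfonate, via trimethylsilyl ether 3 (not isolated), via lithium silylphenolate 4 (not isolated)
Conditions: HMDS, THF, reflux, then evaporation; n-BuLi, THF, −100 °C to −78 °C; Tf2O, −100 °C to rt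
Reagents that add atoms: hexamethyldisilazane, C[Si](C)(C)N[Si](C)(C)C; trifluoromethanesulfonic anhydride, O=S(=O)(OS(=O)(=O)C(F)(F)F)C(F)(F)F
Why: O-silylation, bromine–lithium exchange and retro-Brook 1,3 O-to-C silyl shift (driven by formation of the lithium phenolate) followed by O-triflation is the standard one-pot route from ortho-bromophenols to ortho-silylaryl triflates.

**Step 3**
Reactants: 6 3-bromo-4,5-dimethoxybenzaldehyde
Product: 8 3-bromo-4,5-dimethoxyphenol, via aryl formate 7 (not isolated)
Conditions: mCPBA, CH2Cl2, rt; aq. NaHCO3 wash; then K2CO3 (cat.), MeOH, rt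
Reagents that add atoms: 3-chloroperoxybenzoic acid, OOC(=O)c1cccc(Cl)c1
Why: Baeyer–Villiger (Dakin-type) oxidation; the para-methoxy group makes the aryl group migrate in preference to hydride, and the resulting formate is cleaved by methanolysis.

**Step 4**
Reactants: 8 3-bromo-4,5-dimethoxyphenol
Product: 9 5-(benzyloxy)-1-bromo-2,3-dimethoxybenzene
Conditions: BnBr, K2CO3, DMF, rt
Reagents that add atoms: benzyl bromide, BrCc1ccccc1
Why: Williamson etherification of the only acidic OH; the benzyl ether should survive organolithium, fluoride and carbonate conditions and be cleavable by BCl3 at the end.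

**Step 5**
Reactants: 9 5-(benzyloxy)-1-bromo-2,3-dimethoxybenzene; 10 ethynyltrimethylsilane
Product: 11 {[5-(benzyloxy)-2,3-dimethoxyphenyl]ethynyl}trimethylsilane
Conditions: Pd(PhCN)2Cl2 (cat.), [(t-Bu)3PH]BF4 (cat.), CuI (cat.), i-Pr2NH, dioxane, rt to 50 °C
Reagents that add atoms: none
Why: Sonogashira coupling; the bulky electron-rich tri-tert-butylphosphine lets zerovalent palladium insert into the electron-rich, ortho-substituted aryl bromide under mild conditions, and the silyl cap prevents double arylation.

**Step 6**
Reactants: 11 {[5-(benzyloxy)-2,3-dimethoxyphenyl]ethynyl}trimethylsilane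
Product: 12 5-(benzyloxy)-1-ethynyl-2,3-dimethoxybenzene
Conditions: K2CO3 (cat.), MeOH/THF, rt
Reagents that add atoms: none
Why: Methanolysis of the alkynyl C–Si bond (protodesilylation) is fast and leaves the ethers untouched.

**Step 7**
Reactants: 12 5-(benzyloxy)-1-ethynyl-2,3-dimethoxybenzene
Product: 14 3-[5-(benzyloxy)-2,3-dimethoxyphenyl]prop-2-ynoic acid, via lithium arylacetylide 13 (not isolated)
Conditions: n-BuLi, THF, −78 °C; CO2 (dry gas), −78 °C to rt; aq. HCl
Reagents that add atoms: carbon dioxide, O=C=O
Why: Deprotonation of the terminal alkyne at −78 °C is much faster than ring or benzylic lithiation, and carboxylation of the acetylide with CO2 is the standard route to arylpropiolic acids.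

**Step 8**
Reactants: 5 3,4,5-trimethoxy-2-(trimethylsilyl)phenyl trifluoromethanesulfonate; 14 3-[5-(benzyloxy)-2,3-dimethoxyphenyl]prop-2-ynoic acid
Product: 16 3-[5-(benzyloxy)-2,3-dimethoxyphenyl]-1-(6-hydroxy-2,3,4-trimethoxyphenyl)prop-2-yn-1-one, via 3,4,5-trimethoxybenzyne 15 (not isolated)
Conditions: CsF (4 equiv), 5 (1.5 equiv), THF, 125 °C, sealed tube; aq. NH4Cl
Reagents that add atoms: none
Why: Fluoride attacks silicon of 5 and triflate leaves, releasing aryne 15, to which the cesium carboxylate of 14 adds through oxygen at the aryne carbon remote from the flanking methoxy group (future C8a), leaving the aryl anion ortho to that methoxy group (future C4a). This anion attacks the neighbouring ester carbonyl through a four-membered alkoxide whose collapse moves the alkynoyl group from oxygen to carbon and frees the phenoxide, an anionic Fries-type 1,3-acyl shift that forms O1–C8a and C4–C4a in one event. The closest known reaction type is the insertion of arynes into the acyl C–O bond of carboxylic acids to give ortho-hydroxyaryl ketones, run in hot THF so that acyl transfer outruns protonation of the aryl anion to the simple aryl ester. No ring is closed and no stereocentre is formed in this step. The selectivity needed is the orientation of addition, secured by the methoxy group beside the aryne bond, whose inductive pull and distortion of the aryne steer the nucleophile to the distal carbon; attack of the aryl anion on the carbonyl carbon instead of the alkyne is secured by the preferred Z ester conformation, which holds the carbonyl next to the anion and turns the alkyne away.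

**Step 9**
Reactants: 16 3-[5-(benzyloxy)-2,3-dimethoxyphenyl]-1-(6-hydroxy-2,3,4-trimethoxyphenyl)prop-2-yn-1-one
Product: 17 2-[5-(benzyloxy)-2,3-dimethoxyphenyl]-5,6,7-trimethoxy-4H-chromen-4-one
Conditions: K2CO3, acetone, reflux
Reagents that add atoms: none
Why: Intramolecular oxa-Michael addition of the phenoxide to the ynone; in an aprotic medium the 6-endo-dig closure to the pyranone is expected to prevail over 5-exo-dig closure to an aurone, and no stereocentre arises.

**Step 10**
Reactants: 17 2-[5-(benzyloxy)-2,3-dimethoxyphenyl]-5,6,7-trimethoxy-4H-chromen-4-one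
Product: 18 5-hydroxy-2-(5-hydroxy-2,3-dimethoxyphenyl)-6,7-dimethoxy-4H-chromen-4-one
Conditions: BCl3 (5 equiv), pentamethylbenzene, CH2Cl2, −78 °C to 0 °C; MeOH/H2O quench
Reagents that add atoms: none
Why: Lewis-acid ether cleavage; BCl3 with a cation scavenger removes aryl benzyl ethers at low temperature, and chelation of boron between the C4 carbonyl and the peri 5-methoxy group activates that methyl ether alone, while the unchelated methyl ethers should survive at or below 0 °C.

**Compound list**
1 | 3,4,5-trimethoxyphenol | COc1cc(O)cc(OC)c1OC | starting material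
2 | 2-bromo-3,4,5-trimethoxyphenol | COc1cc(O)c(Br)c(OC)c1OC | intermediate
3 | (2-bromo-3,4,5-trimethoxyphenoxy)trimethylsilane | COc1cc(O[Si](C)(C)C)c(Br)c(OC)c1OC | intermediate
4 | lithium 3,4,5-trimethoxy-2-(trimethylsilyl)phenolate | [Li+].[O-]c1cc(OC)c(OC)c(OC)c1[Si](C)(C)C | intermediate
5 | 3,4,5-trimethoxy-2-(trimethylsilyl)phenyl trifluoromethanesulfonate | COc1cc(OS(=O)(=O)C(F)(F)F)c([Si](C)(C)C)c(OC)c1OC | intermediate
6 | 3-bromo-4,5-dimethoxybenzaldehyde | COc1cc(C=O)cc(Br)c1OC | starting material
7 | 3-bromo-4,5-dimethoxyphenyl formate | COc1cc(OC=O)cc(Br)c1OC | intermediate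
8 | 3-bromo-4,5-dimethoxyphenol | COc1cc(O)cc(Br)c1OC | intermediate
9 | 5-(benzyloxy)-1-bromo-2,3-dimethoxybenzene | COc1cc(OCc2ccccc2)cc(Br)c1OC | intermediate
10 | ethynyltrimethylsilane | C#C[Si](C)(C)C | starting material
11 | {[5-(benzyloxy)-2,3-dimethoxyphenyl]ethynyl}trimethylsilane | COc1cc(OCc2ccccc2)cc(C#C[Si](C)(C)C)c1OC | intermediate
12 | 5-(benzyloxy)-1-ethynyl-2,3-dimethoxybenzene | COc1cc(OCc2ccccc2)cc(C#C)c1OC | intermediate
13 | lithium [5-(benzyloxy)-2,3-dimethoxyphenyl]acetylide | [Li]C#Cc1cc(OCc2ccccc2)cc(OC)c1OC | intermediate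
14 | 3-[5-(benzyloxy)-2,3-dimethoxyphenyl]prop-2-ynoic acid | OC(=O)C#Cc1cc(OCc2ccccc2)cc(OC)c1OC | intermediate
15 | 3,4,5-trimethoxybenzyne (1,2-didehydro-3,4,5-trimethoxybenzene) | COC1=CC#CC(OC)=C1OC | intermediate
16 | 3-[5-(benzyloxy)-2,3-dimethoxyphenyl]-1-(6-hydroxy-2,3,4-trimethoxyphenyl)prop-2-yn-1-one | COc1cc(O)c(C(=O)C#Cc2cc(OCc3ccccc3)cc(OC)c2OC)c(OC)c1OC | intermediate
17 | 2-[5-(benzyloxy)-2,3-dimethoxyphenyl]-5,6,7-trimethoxy-4H-chromen-4-one | COc1cc(OCc2ccccc2)cc(-c2cc(=O)c3c(OC)c(OC)c(OC)cc3o2)c1OC | intermediate
18 | 5-hydroxy-2-(5-hydroxy-2,3-dimethoxyphenyl)-6,7-dimethoxy-4H-chromen-4-one | COc1cc(O)cc(-c2cc(=O)c3c(O)c(OC)c(OC)cc3o2)c1OC | target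

**Step count and risks**
Total steps: 10. Longest linear sequence: 8 steps (steps 3 to 10, from 6 to 18).

Steps most likely to fail:

Step 8. The aryl anion may be protonated before the acyl group shifts, so that only O-arylation takes place. The propiolate may lose CO2 at 125 °C, or the product phenoxide may be arylated by a second aryne. Fallback, setting out from 1 and 12 and rejoining at 17: 3,4,5-trimethoxyphenol 1 would be iodinated with N-iodosuccinimide to 2-iodo-3,4,5-trimethoxyphenol F1. F1, alkyne 12 and carbon monoxide would then be joined in a carbonylative Sonogashira coupling (PdCl2(PPh3)2, Et3N, CO 1 atm, DMF). The aroylpalladium species from F1 acylates the alkyne to ynone 16 in the flask, and DBU added at the end closes it to flavone 17, from which step 10 follows.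

Step 10. Demethylation may go too far (loss of the 6-methyl ether beside the boron chelate or of a ring B methyl ether), or the released benzyl cation may C-benzylate the electron-rich rings. Fallback, setting out from 17 and rejoining at 18: the benzyl ether would first be removed by hydrogenolysis (H2, Pd/C, EtOAc/MeOH) to give 2-(5-hydroxy-2,3-dimethoxyphenyl)-5,6,7-trimethoxy-4H-chromen-4-one F2. The chelated 5-methyl ether of F2 would then be cleaved on its own with AlCl3 in MeCN to give 18.

Step 9. The ring may close in the 5-exo mode to the aurone skeleton, or conversion may stall. Fallback, setting out from 16 and rejoining at 17: diethylamine in EtOH at rt would add to the ynone to give the enaminone (2E)-3-[5-(benzyloxy)-2,3-dimethoxyphenyl]-3-(diethylamino)-1-(6-hydroxy-2,3,4-trimethoxyphenyl)prop-2-en-1-one F3, whose double-bond geometry is of no consequence. On warming with a little AcOH the phenol adds to the amine-bearing carbon and diethylamine is expelled, an addition–elimination sequence that can only give the six-membered ring of 17.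

**Further compounds**
F1 | step 8 | 2-iodo-3,4,5-trimethoxyphenol | COc1cc(O)c(I)c(OC)c1OC
F2 | step 10 | 2-(5-hydroxy-2,3-dimethoxyphenyl)-5,6,7-trimethoxy-4H-chromen-4-one | COc1cc(O)cc(-c2cc(=O)c3c(OC)c(OC)c(OC)cc3o2)c1OC
F3 | step 9 | (2E)-3-[5-(benzyloxy)-2,3-dimethoxyphenyl]-3-(diethylamino)-1-(6-hydroxy-2,3,4-trimethoxyphenyl)prop-2-en-1-one | CCN(CC)/C(=C/C(=O)c1c(O)cc(OC)c(OC)c1OC)c1cc(OCc2ccccc2)cc(OC)c1OC
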